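**One step.** A one-step first-order world has one time constant: the fraction left falls by the same factor in each equal stretch of time, whatever the charge. In the runs below, intermediate rises first, while target and side product lag behind it, so you need more than a clock.

| flask | substrate | remark | time |
|---|---|---|---|
| noon | 0.46 M | run made earlier |  |
| dusk | 0.73 M | run made earlier |  |
| flask | 0.33 M |  | 30 min |

| run | time / min | target / % | intermediate / % | side product / % |
|---|---|---|---|---|
| noon | 2.50 | 3.2 | 16.1 | 4.3 |
| noon | 5.00 | 10.9 | 24.6 | 6.8 |
| noon | 8.00 | 16.3 | 23.6 | 13.5 |
| noon | 10.0 | 24.1 | 22.2 | 16.1 |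
| noon | 12.0 | 30.0 | 21.2 | 21.6 |
| noon | 15.0 | 37.6 | 17.0 | 24.7 |
| noon | 20.0 | 44.1 | 10.9 | 30.4 |
| dusk | 1.00 | 1.8 | 7.1 | 0.8 |
| dusk | 3.00 | 4.1 | 18.8 | 1.7 |
| dusk | 5.00 | 10.7 | 22.1 | 6.6 |
| dusk | 8.00 | 18.2 | 24.8 | 11.4 |
| dusk | 10.0 | 25.2 | 23.3 | 15.0 |
| dusk | 15.0 | 35.6 | 15.4 | 23.4 |
| dusk | 20.0 | 44.5 | 11.3 | 29.7 |

(standard deviation of a reading: 1 percentage point)

- a reading or a percentage of target counts all its forms, free or not

- how much target the flask holds at 30 min, in percent of the substrate charged
- how much intermediate the flask holds at 30 min, in percent of the substrate charged
- how much side product the flask holds at 30 min, in percent of the substrate charged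

**The share.** The last readings of both runs, pooled, give 0.596 as the target share, the fraction of finished material that is target; chemists call this the selectivity. Is one number enough? For the split, yes: at 10.0 min it reads 0.600 at noon and 0.627 at dusk, close within the scatter. For amounts, no: it holds no time.

**Going round.** As a first answer, call the whole charge finished: target is the share itself. Now put back what is unfinished. Substrate, the charge minus the three readings, averages 0.145 at 20.0 min. Raised to the power 1.50, as in a one-step world, that gives an estimate of 0.0555 at 30 min. The intermediate readings there average 0.763 of that substrate; holding that ratio gives 0.0423. Going round once more, my reckoning for the flask, charged below both runs, carries their percentages over unchanged and is target 0.538 and side product 0.364.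

**The forecast.** It holds that “every step looks first order” and gives target 54 %, intermediate 4.7 % and side product 36.3 %; its intermediate is higher than mine.

**The flask.**

    intermediate → target (k = 0.125 min⁻¹)
    crystals ⇌ target, rate k2*(cs2 - [target]) while solid is left; crystals form when [target] > cs2 (solubility = 37.0 mM, k = 6.54 min⁻¹)
    intermediate → side product (k = 0.0842 min⁻¹)
    substrate → intermediate (k = 0.0992 min⁻¹)

At 30 min the flask holds target 54.1 %, intermediate 4.43 % and side product 36.4 %, so the forecast stands within its margins. Crystals make up 42.8 % of the charge, counted in the target, and the limit of solubility leaves the amount of target unchanged. Read the same flask at 8.0 min: substrate 45.2 % and intermediate 23.9 % are unfinished, so the share gives 0.184 of the charge as target, and that reading holds 18.5 %.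

The numbers in the tables were generated by integration with constants of no real substance; scatter was added.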